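In this flask one number stays put while the concentrations move: the share of used starting material that becomes target.

starting material 0.14 M; gas phase 20 mM (held); catalyst 21 mM; time 12 h

    gas phase ⇌ dissolved gas, rate k1*(csat - [dissolved gas]) (k1 = 1.4 /h, csat = 20 mM)
    starting material + dissolved gas + catalyst → catalyst + target (k2 = 820 /M²/h)
    starting material + dissolved gas → uncatalysed product (k3 = 2.9 /M/h)
    dissolved gas + target ⇌ idle adduct, settled at all times (K4 = 30 /M)

- target is meant together with its idle adduct
- at the start none of the gas is dissolved
- run time (flask): 12 h

- the target and idle adduct together standing at 12 h, as a percentage of the starting material charged
- concentration of dissolved gas in solution at 6.0 h, in percent of saturation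
- the change that raises the amount of target and idle adduct together at 12 h, in percent of the starting material charged most ("none" if none brings more than 2 percentage points) (north-east / south / south-east / none)
- amount of target and idle adduct together at 12 h, in percent of the starting material charged, after north-east

- north-east: doubling the saturation concentration of gas phase, all else as stated
- south: doubling the amount of catalyst, all else as stated
- south-east: doubling the transfer coefficient of step 1, all else as stated

I write S for starting material, c for dissolved gas and f for the fraction of S left. The catalysed and the uncatalysed step each take one S and one dissolved gas, and the catalyst comes back. So S and c cancel from their ratio. With a the catalysed constant times the catalyst charged, 17.2 /M/h, and b the uncatalysed constant, 2.9 /M/h: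

s = a/(a + b) = 85.6%

This s, the selectivity, is the share of used starting material that becomes target. The idle adduct counts as target, so I reckon with what is left:

y = s·(1 − f)

First instants: nothing is dissolved, and gas crosses at 28.0 mM/h. The solution removes dissolved gas at a rate constant u = (a + b)·S, here 2.82 /h. Dissolved gas therefore climbs with a time constant of 0.237 h toward

c = k1·csat/(k1 + u) = 6.64 mM

S then decays with a time constant of 7.49 h, far slower than that.

Middle: as S falls, u falls and c climbs toward saturation. The idle adduct starts to hold gas, which delays S but leaves s as it is.

End: if c stayed at its early value,

f = exp(−(a + b)·c·t) = 20.1%, so y = 68.4%

Since c climbs, I expect y above that and below s. My reckoning stops at this range. North-east doubles the saturation concentration and south-east doubles the transfer coefficient, so both move f and leave s as it is. South doubles the amount of catalyst, which doubles a and moves the cap itself, to 92.2%, so I choose south.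

The forecast gives y 77.2%, sat 46%, best south and yb 85.4%, on the ground that “both S-consuming steps are first order in dissolved gas, so selectivity is fixed”. Its y is one number inside my range.

The simulation gives y 77.2%, sat 47.1% and yb 85.4%. Best is south, gaining 13 percentage points against 8.2 points for north-east and 5.6 points for south-east.

In this flask 9.8% of the starting material is left at 12 h, so s gives 77.2%, which is the simulated y. Taking the uncatalysed step away lifts this flask from 77.2% to 86.7%. That is the largest single effect, 42% of what is missing, and it acts together with the hour of reading. A reading of this flask ten times later gives 85.6%, which is s.

In the neighbour flask read at 5.0 h, 50% of the starting material is left, so s gives 42.8%. The simulated neighbour stands at 43.0%.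

(All constants are assumed.)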